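I counted turnovers.

| setting | Wednesday's | Thursday's | north-west | east |
|---|---|---|---|---|
| starting material | 0.020 M (fed, over 80 s) | 0.020 M (fed, over 80 s) | 0.020 M | 0.020 M (fed, over 80 s) |
| second substrate | 0.020 M | 0.020 M | 0.0200 M | 0.0200 M |
| precatalyst | 2 µM | 3 µM | 4.0 µM | 4.0 µM |
| remark | run made earlier; the fed solution adds 0.20 times the starting volume | run made earlier; the fed solution adds 0.20 times the starting volume | everything together at the start, the whole solution of starting material included, so that from the start the volume is larger by 0.20 times the starting volume | the fed solution adds 0.20 times the starting volume |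
| time |  |  | 40 min | 25 min |

| run | time / min | target / % | starting material / % |
|---|---|---|---|
| Wednesday's | 4.00 | 1.9 | 92.7 |
| Wednesday's | 8.00 | 4.9 | 84.1 |
| Wednesday's | 12.0 | 8.3 | 76.5 |
| Wednesday's | 15.0 | 9.9 | 70.8 |
| Wednesday's | 20.0 | 14.2 | 62.5 |
| Wednesday's | 25.0 | 18.0 | 52.7 |
| Thursday's | 4.00 | 3.4 | 93.3 |
| Thursday's | 8.00 | 8.1 | 81.9 |
| Thursday's | 12.0 | 12.5 | 71.9 |
| Thursday's | 15.0 | 15.9 | 65.1 |
| Thursday's | 20.0 | 20.9 | 55.3 |
| Thursday's | 25.0 | 26.1 | 46.1 |

(each reading ± 0.5 percentage points)

- the flask that ends with the higher amount of target, in percent of the starting material charged, or "neither" when 2 percentage points or less lies between them (north-west / east / neither)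
- final target, as a percentage of the starting material charged, in north-west
- final target, as a percentage of the starting material charged, in east

- charges are per starting volume, the dose included; the dosed solution carries all of it

Pooling both runs from 4.00 min to 12.0 min, I read the turnover rate, target made per precatalyst charged per minute, as 77.5 /min. From 15.0 min to 25.0 min it read 73.2 /min, lower than before. So the slowing was a factor 0.945, a loose reading given a scatter of 0.5 percentage points. Thursday's starting material read 81.9 % at 8.00 min and 55.3 % at 20.0 min, the middles of those windows.

For east, I ran the later rate from the end of the feed to 25 min, which gave 34.6 %. I expected north-west to run further down, so I applied the factor 3 times to the first rate as a mean over 40 min, which gave 52.2 %. I backed north-west, ahead by 18 points.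

The forecast chose north-west, with 51 % there and 33.5 % in east, less than my north-west figure and less than my east figure: “Its longer time clearly wins.”

The flasks gave 49.3 % in north-west and 34.5 % in east, so north-west made more.

    complex B → enzyme + second product (k = 11000 /min)
    starting material → uncatalysed product (k = 0.0160 /min)
    complex A → enzyme + target (k = 110 /min)
    second substrate + enzyme ⇌ complex B (K = 1800 /M, k = 68000 /M/s)
    precatalyst → enzyme (k = 1.20 /min)
    complex B → spent catalyst (k = 0.00770 /min)
    starting material + enzyme ⇌ complex A (K = 190 /M, k = 35000 /M/s)

North-west made 2470 turnovers, a mean of 61.6 /min, slower than the first rate. It still held 17 % of its starting material at 40.0 min. The neighbour repeats north-west with 0.080 M of starting material. The first rate held over 40 min gives 15.5 % of that charge. That neighbour gave 18.8 %, which is 3760 turnovers, a mean of 93.9 /min, faster than the first rate. Its uncatalysed product reached 42.4 %.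

The earlier runs and the new flask are calculated for substances that don't exist.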